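A small charge of starting material, 0.10 M, meets 3.00 equiv of coupling partner and 1.00 equiv of scavenger, and I ask how much target each way of mixing them gives.

| flask | starting material | coupling partner | scavenger | remark | time |
|---|---|---|---|---|---|
| beta | 0.10 M | 3 equiv | 1 equiv | run made earlier |  |
| delta | 0.10 M | 3 equiv | 1.4 equiv | run made earlier |  |
| theta | 0.10 M | 3 equiv | 2.2 equiv | run made earlier |  |
| gamma | 0.050 M | 3 equiv | 1 equiv | run made earlier |  |
| blue | 0.10 M | 3.00 equiv | 1.00 equiv | a closed flask charged with all of it at once and left for 40 h | 40 h |
| grey | 0.10 M (fed, over 40.0 h) | 3.00 equiv | 1.00 equiv | all but starting material at the start; starting material goes in evenly over 40.0 h, the run ends at 40 h | 40 h |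
| teal | 0.10 M | 3.00 equiv (fed, over 40.0 h) | 1.00 equiv | a stirred flask in which coupling partner is dosed at a steady rate over 40.0 h without added volume, worked up at 40 h | 40 h |
| red | 0.10 M | 3.00 equiv | 1.00 equiv | one stirred flow tank at steady state, fed with the mixture as stated, mean residence time 40 h |  |

| run | time / h | target / % | starting material / % |
|---|---|---|---|
| beta | 3.00 | 92.6 | 5.7 |
| beta | 6.00 | 99.0 | 2.0 |
| beta | 10.0 | 100.5 | 0.8 |
| beta | 15.0 | 101.6 | 0 |
| beta | 20.0 | 100.7 | 0.6 |
| beta | 25.0 | 98.3 | 0 |
| delta | 3.00 | 92.6 | 5.8 |
| delta | 5.00 | 98.3 | 2.3 |
| delta | 8.00 | 101.8 | 0 |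
| delta | 12.0 | 101.8 | 0.7 |
| delta | 15.0 | 99.7 | 0.2 |
| delta | 25.0 | 99.8 | 0 |
| delta | 40.0 | 99.1 | 1.4 |
| theta | 6.00 | 97.3 | 1.4 |
| theta | 12.0 | 99.8 | 1.2 |
| theta | 15.0 | 100.6 | 0 |
| theta | 25.0 | 100.2 | 0 |
| theta | 30.0 | 100.6 | 0 |
| theta | 40.0 | 100.3 | 0.8 |
| gamma | 3.00 | 75.6 | 24.2 |
| gamma | 6.00 | 93.8 | 5.0 |
| gamma | 12.0 | 100.1 | 0.3 |
| gamma | 20.0 | 100.6 | 0 |
| gamma | 40.0 | 100.0 | 0 |

(readings scatter by 1 percentage point)

- percentages count the starting material that a species holds: one homo dimer counts as two
- released group is meant together with its idle adduct
- the stated concentrations are those of everything mixed, before any reaction; amounts are the same in each set-up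
- what was read earlier has a scatter of 1 percentage point, one standard deviation
- steps that have been proposed: starting material + released group <-> idle adduct; 2 starting material -> homo dimer; starting material + coupling partner -> target + released group; scavenger + released group -> scavenged by-product
- the feed brings no volume worth counting
- the earlier runs were made in a closed, stirred flask

1. the set-up with the highest amount of target at the outlet or at the end, in percent of the starting material put in ("none" if the first two lie within 2 percentage points) (blue / grey / teal / red / none)
2. amount of target at the outlet or at the end, in percent of the starting material put in, blue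
3. amount of target at the outlet or at the end, in percent of the starting material put in, grey
4. amount of target at the outlet or at the end, in percent of the starting material put in, teal
5. amount of target at the outlet or at the end, in percent of the starting material put in, red

Delta still reads 99.1 % at 40.0 h, and beta and delta, with different scavenger, read 92.6 % and 92.6 % at 3.00 h, so I reckon with starting material + coupling partner. Let x be the starting material as a fraction of its charge, b the partner on the same scale, q its equivalents, and s its surplus over the charge, 2.00. Then x falls by c·x·b per hour, c being the rate constant times the charged concentration, and in a closed flask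

ln[b/(q·x)] = c·s·t.

Gamma holds x = 24.2 % at 3.00 h, which gives a reading of c = 0.188 h⁻¹. Blue's concentration is twice gamma's, so c = 0.376 h⁻¹ there. Over 40 h this gives

N = c·s·t = 30.1,

the clearing number: how many e-foldings surplus partner allows the starting material.

Blue: x = (s/q)·exp(−N) = <0.001 %, so nearly all becomes target.

Grey: near the end I set the feed per hour, the charge over t, equal to c·x·s, so x is about the inverse of N and target about 96.7 %.

Red: the same balance with the outflow counted makes x about the inverse of one plus N, so target is about 96.8 %.

Teal: the dosed partner equals the charge of starting material at 13.3 h, and a mean surplus of s/2 over the remaining 26.7 h gives N = 10.0. That multiplies x by about 4.44 × 10⁻⁵, so I expect teal within 2 percentage points of blue, less any homo dimer formed, which I have not reckoned.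

The forecast gives 100 %, 96.7 %, 99 % and 96.9 % for blue, grey, teal and red, best none, and says of teal: “The unseen dimer could cost a few percent at most”.

The flasks give 99.9 %, 97.0 %, 98.8 % and 96.9 %, best none.

    starting material + released group ⇌ idle adduct, settled at all times (K = 16.0 L mol⁻¹)
    2 starting material → homo dimer (k = 0.00871 L mol⁻¹ h⁻¹)
    starting material + coupling partner → target + released group (k = 4.18 L mol⁻¹ h⁻¹)
    scavenger + released group → scavenged by-product (k = 72.6 L mol⁻¹ h⁻¹)

A neighbouring flask is blue with 0.750 equiv of partner. The surplus now lies with the starting material, 0.250 of the charge, and the partner becomes the limiting reagent. The same number is N = c·u·t = 3.76, so I reckon 0.582 % of the partner's charge left and target near 75.0 %. That flask ends with 0.44 % of its partner, 24 % of its starting material and 74.7 % target.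

The earlier runs and the new flask are calculated for substances that don't exist; noise was put on by code.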